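We must decide how far the nucleophile can be cut below the 2.1 equiv of the dawn run, so we first ask what one electrophile costs in nucleophile.

| flask | electrophile | nucleophile | gas | remark | time |
|---|---|---|---|---|---|
| dawn | 0.21 M | 2.1 equiv | 70 mM (held) | run made earlier |  |
| delta | 0.21 M | 1.80 equiv | 70 mM (held) |  | 5.0 h |
| eta | 0.21 M | 1.40 equiv | 70 mM (held) |  | 5.0 h |
| epsilon | 0.21 M | 1.10 equiv | 70 mM (held) |  | 5.0 h |

dawn run (percent of the electrophile charged)

| time / h | electrophile / % | product / % |
|---|---|---|
| 0.833 | 47 | 52 |
| 1.50 | 31 | 69 |
| 2.50 | 21 | 75 |
| 3.00 | 19 | 81 |
| 4.00 | 15 | 86 |
| 5.00 | 12 | 86 |

(standard deviation of a reading: 1.5 percentage points)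

- at the start none of the gas is in solution

- part of the electrophile that has reacted at the end, delta
- part of the electrophile that has reacted at the end, eta
- part of the electrophile that has reacted at the end, epsilon
- what raising the equivalents of nucleophile from its lowest to its highest value here does to the part of the electrophile that has reacted (changes below 5 percentage points count as none) (it falls / it rises / no change)

In the dawn run, one over the fraction of electrophile left, less one, divided by the time, reads 1.50 /h at 2.50 h and 1.47 /h at 5.00 h, about the same. Within the scatter, that reads as a second-order curve in electrophile. We read it as nucleophile falling in step with electrophile, which needs two nucleophile lost per electrophile.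

How far can each flask go, then? On that reading, below two equivalents the nucleophile is the limiting reagent. Delta has 90.0%, eta 70.0% and epsilon 55.0% as what we call the ceiling: the equivalents divided by two, the part of the electrophile the charge pays for at two nucleophile each. The dawn ceiling, 105%, is more than the electrophile charged, so that run met none.

How fast is the ceiling approached? The gap closes on a time of one over the dawn figure times the room between ceiling and full conversion. That gives 1.52 h for epsilon, shorter than the 5.0 h allowed, but 6.82 h for delta, longer. Integrating, with 2.27 h for eta, we commit to 82.4% for delta, 67.5% for eta and 54.1% for epsilon, a rise of 28 percentage points.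

The forecast differs: 88% for delta, 88% for eta, 87% for epsilon and, for the trend, no change, since the nucleophile “shows no visible effect”.

The flasks give 80.5% for delta, 66.2% for eta and 53.4% for epsilon. For the part reacted, with the equivalents raised from lowest to highest, the answer is: it rises, by 27 points.

    electrophile + nucleophile ⇌ acid set free + product (K = 0.440, k = 0.0490 /M/min)
    nucleophile + acid set free ⇌ protonated nucleophile, settled at all times (K = 26000 /M)
    acid set free + free base ⇌ salt of the base (K = 1000 /M, k = 0.200 /M/min)
    gas ⇌ free base, rate k4*(csat - [free base]) (kL = 0.950 /min)

At 5.00 h epsilon stands under its ceiling of 55.0%, with 3.5% of its nucleophile left unbound and 0.111 M of protonated nucleophile; at 50.0 h it reads 60.9%, above that ceiling. The neighbouring flask is epsilon with 2.80 equiv of nucleophile. Its ceiling is 140%, more than the electrophile charged, and the same reckoning gives 98.4%. That flask gives 97.4%, with 2.6% of its electrophile and 30% of its nucleophile still unbound.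

The runs come from a simulation for an exercise; noise was put on by code.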